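**Retrosynthetic overview**

- Ring D (C1'–C4', C4a', C8a') is closed last, at C1'–C2', by a proline-catalysed dienamine aldol of an enone arm on C4a' onto an aldehyde on C8a'; this sets C1' (S) and C2' (R), trans.
- The arm comes from cross-metathesis (C2'=C3') of a methallyl group coupled to C4a'–Cl, the aldehyde from phenoxide-directed ortho-formylation at C8a', and the C2 acetyl from a Fries rearrangement of the ring-A naphthol.
- Ring A (C1–C4 on the C4a–C8a fusion) is cut at C8a–C1, C4a–C4 and C2–C3, giving a C4a≡C8a aryne and pentane-2,4-dione. The feature used is that the C8 oxygen sits directly beside C8a and C1–OH must end peri to it, so this oxygen can steer the acyl carbon to C8a and the alkyl carbon to C4a.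
- The aryne precursor (an ortho-silyl aryl triflate of ring B carrying ring C on C7) comes from a Suzuki biaryl coupling (C7–C7'), carbamate-directed silylation between the two oxygens, and triflation.
- Ring order: rings B and C are bought as benzene rings, ring A is built in step 5, ring D in step 12.

Key step: step 5

Remark: unprimed locants and rings A/B refer to the aromatic naphthalene half, primed locants and rings C/D to the 1,2-dihydronaphthalene half. The C7–C7' axis has only two ortho substituents and is treated as freely rotating, so C1' (S) and C2' (R) are the only stereo-elements to control.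

**Route**

Step 1
Reactants: 1 4-bromo-3-methoxyphenol; 2 (4-chloro-2-methoxyphenyl)boronic acid
Product: 3 4-(4-chloro-2-methoxyphenyl)-3-methoxyphenol
Conditions: Pd(PPh3)4 (3 mol%), K2CO3, 1,4-dioxane/H2O, 90 °C
Reagents that add atoms: none
Why: Suzuki–Miyaura coupling in which the PPh3-ligated catalyst should insert into the C–Br bond of 1 and leave the C–Cl bond of 2 untouched, the bromine of 1 fixing the biaryl bond para to the phenol oxygen without any regiochemical question.

Step 2
Reactants: 3 4-(4-chloro-2-methoxyphenyl)-3-methoxyphenol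
Product: 4 4-(4-chloro-2-methoxyphenyl)-3-methoxyphenyl N-(propan-2-yl)carbamate
Conditions: i-PrNCO, Et3N (cat.), CH2Cl2, rt
Reagents that add atoms: isopropyl isocyanate, CC(C)N=C=O
Why: Addition of the phenol to the isocyanate gives an N-isopropyl carbamate, a strong ortho-directing group that can later be removed under mild base.

Step 3
Reactants: 4 4-(4-chloro-2-methoxyphenyl)-3-methoxyphenyl N-(propan-2-yl)carbamate
Product: 8 4-(4-chloro-2-methoxyphenyl)-3-methoxy-2-(trimethylsilyl)phenyl N-(propan-2-yl)carbamate, via N-silyl carbamate 5 (not isolated), via aryllithium 6 (not isolated), via bis-silyl carbamate 7 (not isolated)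
Conditions: TMSOTf, TMEDA, Et2O, 0 °C to rt; n-BuLi (2.2 equiv), TMEDA, −78 °C; TMSCl, −78 °C to rt; aq. NH4Cl work-up
Reagents that add atoms: chlorotrimethylsilane, C[Si](C)(C)Cl
Why: Directed ortho-metalation of the carbamate silylated in situ on nitrogen should take the position flanked by the carbamate and the methoxy group, which both acidify and coordinate there, while the short reaction at −78 °C with only one effective equivalent of base should spare the chloroanisole ring.

Step 4
Reactants: 8 4-(4-chloro-2-methoxyphenyl)-3-methoxy-2-(trimethylsilyl)phenyl N-(propan-2-yl)carbamate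
Product: 10 4-(4-chloro-2-methoxyphenyl)-3-methoxy-2-(trimethylsilyl)phenyl trifluoromethanesulfonate, via silyl phenol 9 (not isolated)
Conditions: DBU, Et2NH, MeCN, 40 °C; then PhNTf2, rt
Reagents that add atoms: N-phenylbis(trifluoromethanesulfonimide), O=S(=O)(N(c1ccccc1)S(=O)(=O)C(F)(F)F)C(F)(F)F
Why: E1cB cleavage of the N–H carbamate releases the phenoxide (the isocyanate is trapped by diethylamine), and O-triflation with the mild triflimide reagent should leave the aryl–silicon bond intact.

Step 5
Reactants: 10 4-(4-chloro-2-methoxyphenyl)-3-methoxy-2-(trimethylsilyl)phenyl trifluoromethanesulfonate; 11 pentane-2,4-dione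
Product: 14 7-(4-chloro-2-methoxyphenyl)-8-methoxy-3-methylnaphthalen-1-ol, via aryne 12 (not isolated), via diketone 13 (not isolated)
Conditions: CsF (3 equiv), MeCN, 80 °C; then K2CO3 (0.5 equiv), 80 °C, one pot
Reagents that add atoms: none
Why: Fluoride removes the silyl group of 10 and triflate leaves, giving aryne 12 with its strained bond between C4a and C8a. The caesium enolate of 11 adds through its central carbon to C4a, the aryl anion at C8a closes onto the adjacent carbonyl to a benzocyclobutenoxide, and retro-aldol opening leaves an acetyl group on C8a and an acetonyl group on C4a (13); this is the known acyl-alkylation of arynes by insertion into the C–C bond of β-dicarbonyl compounds. K2CO3 then closes ring A by a 6-(enolendo)-exo-trig aldol addition of the acetyl methyl carbon (C2) to the acetonyl carbonyl (C3), and loss of water with tautomerisation gives the naphthol, the known cyclodehydration of such 1,5-diketones to 3-methyl-1-naphthols. No stereocentre is formed. The step needs the enolate to attack C4a and not C8a, which the C8 methoxy group should secure: its inductive pull makes C4a the more electrophilic aryne terminus and stabilises the developing negative charge at C8a, so that C1–OH ends peri to the C8 oxygen. It also needs the aldol to run from the aryl ketone methyl to the aliphatic ketone, which is favoured because the di-ortho-substituted aryl ketone is the poorer electrophile and the benzylic enolate can only close a strained four-membered ring reversibly.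

Step 6
Reactants: 14 7-(4-chloro-2-methoxyphenyl)-8-methoxy-3-methylnaphthalen-1-ol
Product: 15 7-(4-chloro-2-methoxyphenyl)-8-methoxy-3-methylnaphthalen-1-yl acetate
Conditions: Ac2O, pyridine, DMAP (cat.), CH2Cl2, rt
Reagents that add atoms: acetic anhydride, CC(=O)OC(C)=O
Why: O-acylation of the naphthol places the acetyl group on the C1 oxygen, from where the Fries rearrangement can deliver it to C2.

Step 7
Reactants: 15 7-(4-chloro-2-methoxyphenyl)-8-methoxy-3-methylnaphthalen-1-yl acetate
Product: 16 1-[7-(4-chloro-2-methoxyphenyl)-1-hydroxy-8-methoxy-3-methylnaphthalen-2-yl]ethan-1-one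
Conditions: Sc(OTf)3 (10 mol%), toluene, 100 °C
Reagents that add atoms: none
Why: Lewis acid-catalysed Fries rearrangement, in which reversible acyl transfer should settle at C2 because only there is the ketone held as a chelate with the C1 oxygen, and not at C4 or C5.

Step 8
Reactants: 16 1-[7-(4-chloro-2-methoxyphenyl)-1-hydroxy-8-methoxy-3-methylnaphthalen-2-yl]ethan-1-one
Product: 17 1-[7-(4-chloro-2-hydroxyphenyl)-1,8-dihydroxy-3-methylnaphthalen-2-yl]ethan-1-one
Conditions: BBr3 (4 equiv), CH2Cl2, −78 °C to rt; aq. work-up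
Reagents that add atoms: none
Why: Boron tribromide cleavage of both aryl methyl ethers is placed here, before any alkene or aldehyde is present, and the aryl chloride and the chelated ketone should be inert to it.

Step 9
Reactants: 17 1-[7-(4-chloro-2-hydroxyphenyl)-1,8-dihydroxy-3-methylnaphthalen-2-yl]ethan-1-one; 18 4,4,5,5-tetramethyl-2-(2-methylprop-2-en-1-yl)-1,3,2-dioxaborolane
Product: 19 1-{1,8-dihydroxy-7-[2-hydroxy-4-(2-methylprop-2-en-1-yl)phenyl]-3-methylnaphthalen-2-yl}ethan-1-one
Conditions: Pd(OAc)2 (5 mol%), XPhos (10 mol%), K3PO4, THF/H2O (degassed), 65 °C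
Reagents that add atoms: none
Why: Suzuki–Miyaura coupling of an aryl chloride with an allylboronate, in which the bulky biarylphosphine permits insertion into the C–Cl bond, the symmetrical methallyl group gives the same product from either terminus, and the phenols are carried as phenoxides.

Step 10
Reactants: 19 1-{1,8-dihydroxy-7-[2-hydroxy-4-(2-methylprop-2-en-1-yl)phenyl]-3-methylnaphthalen-2-yl}ethan-1-one
Product: 21 3-(7-acetyl-1,8-dihydroxy-6-methylnaphthalen-2-yl)-2-hydroxy-6-(2-methylprop-2-en-1-yl)benzaldehyde, via hydroxymethyl phenol 20 (not isolated)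
Conditions: MgCl2, Et3N, (CH2O)n, THF, reflux; aq. HCl work-up
Reagents that add atoms: paraformaldehyde (as formaldehyde), C=O
Why: Magnesium phenoxide-directed ortho-formylation (Casnati–Skattebøl reaction) is strictly ortho, and C8a' is the only unsubstituted carbon ortho to any of the three phenoxides, the hydroxymethyl intermediate being oxidised in the flask by a second formaldehyde.

Step 11
Reactants: 21 3-(7-acetyl-1,8-dihydroxy-6-methylnaphthalen-2-yl)-2-hydroxy-6-(2-methylprop-2-en-1-yl)benzaldehyde; 22 but-3-en-2-one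
Product: 23 3-(7-acetyl-1,8-dihydroxy-6-methylnaphthalen-2-yl)-2-hydroxy-6-[(2E)-2-methyl-4-oxopent-2-en-1-yl]benzaldehyde
Conditions: second-generation Hoveyda–Grubbs catalyst [RuCl2(H2IMes)(=CH–C6H4-2-Oi-Pr)] (10 mol%), but-3-en-2-one (10 equiv), CH2Cl2, 40 °C
Reagents that add atoms: none
Why: Olefin cross-metathesis between a 1,1-disubstituted alkene and an electron-poor vinyl ketone, neither of which homodimerises readily, should give the trisubstituted enone under neutral conditions that do not enolise the new ketone towards the aldehyde; the alkene geometry is lost in the next step and is not critical.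

Step 12
Reactants: 23 3-(7-acetyl-1,8-dihydroxy-6-methylnaphthalen-2-yl)-2-hydroxy-6-[(2E)-2-methyl-4-oxopent-2-en-1-yl]benzaldehyde
Product: 24 1-[(1S,2R)-7-(7-acetyl-1,8-dihydroxy-6-methylnaphthalen-2-yl)-1,8-dihydroxy-3-methyl-1,2-dihydronaphthalen-2-yl]ethan-1-one
Conditions: (R)-proline (30 mol%), DMSO, rt
Reagents that add atoms: none
Why: Proposed new method: (R)-proline should condense with the enone carbonyl to a conjugated iminium ion, loss of a benzylic C4' proton should give the linear dienamine, and its α-carbon C2' should add to the aldehyde in a 6-(enolexo)-exo-trig closure through the chair-like enamine transition state in which the carboxylic acid hydrogen-bonds the aldehyde oxygen and presents the Si face of C1' to the (E)-enamine, so that C1'–OH and C2'–acetyl come out trans with the (1S,2R) configuration while the double bond moves to C3'=C4'; the closest known reactions are the proline-catalysed 6-enolexo aldolisation of dicarbonyl compounds and α-functionalisation of unsaturated carbonyl compounds through dienamines.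

**Compound list**

1 | 4-bromo-3-methoxyphenol | COc1cc(O)ccc1Br | starting material
2 | (4-chloro-2-methoxyphenyl)boronic acid | COc1cc(Cl)ccc1B(O)O | starting material
3 | 4-(4-chloro-2-methoxyphenyl)-3-methoxyphenol | COc1cc(O)ccc1-c1ccc(Cl)cc1OC | intermediate
4 | 4-(4-chloro-2-methoxyphenyl)-3-methoxyphenyl N-(propan-2-yl)carbamate | COc1cc(OC(=O)NC(C)C)ccc1-c1ccc(Cl)cc1OC | intermediate
5 | 4-(4-chloro-2-methoxyphenyl)-3-methoxyphenyl N-(propan-2-yl)-N-(trimethylsilyl)carbamate | COc1cc(OC(=O)N(C(C)C)[Si](C)(C)C)ccc1-c1ccc(Cl)cc1OC | intermediate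
6 | 2-lithio derivative of 5 (lithium between the carbamate and the methoxy group) | COc1c([Li])c(OC(=O)N(C(C)C)[Si](C)(C)C)ccc1-c1ccc(Cl)cc1OC | intermediate
7 | 4-(4-chloro-2-methoxyphenyl)-3-methoxy-2-(trimethylsilyl)phenyl N-(propan-2-yl)-N-(trimethylsilyl)carbamate | COc1c([Si](C)(C)C)c(OC(=O)N(C(C)C)[Si](C)(C)C)ccc1-c1ccc(Cl)cc1OC | intermediate
8 | 4-(4-chloro-2-methoxyphenyl)-3-methoxy-2-(trimethylsilyl)phenyl N-(propan-2-yl)carbamate | COc1c([Si](C)(C)C)c(OC(=O)NC(C)C)ccc1-c1ccc(Cl)cc1OC | intermediate
9 | 4-(4-chloro-2-methoxyphenyl)-3-methoxy-2-(trimethylsilyl)phenol | COc1c([Si](C)(C)C)c(O)ccc1-c1ccc(Cl)cc1OC | intermediate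
10 | 4-(4-chloro-2-methoxyphenyl)-3-methoxy-2-(trimethylsilyl)phenyl trifluoromethanesulfonate | COc1c(-c2ccc(Cl)cc2OC)ccc(OS(=O)(=O)C(F)(F)F)c1[Si](C)(C)C | intermediate
11 | pentane-2,4-dione | CC(=O)CC(C)=O | starting material
12 | 4-(4-chloro-2-methoxyphenyl)-3-methoxy-1,2-didehydrobenzene (aryne) | COC1=C(C=CC#C1)c1ccc(Cl)cc1OC | intermediate
13 | 1-[2-acetyl-4-(4-chloro-2-methoxyphenyl)-3-methoxyphenyl]propan-2-one | COc1c(-c2ccc(Cl)cc2OC)ccc(CC(C)=O)c1C(C)=O | intermediate
14 | 7-(4-chloro-2-methoxyphenyl)-8-methoxy-3-methylnaphthalen-1-ol | COc1c(-c2ccc(Cl)cc2OC)ccc2cc(C)cc(O)c12 | intermediate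
15 | 7-(4-chloro-2-methoxyphenyl)-8-methoxy-3-methylnaphthalen-1-yl acetate | COc1c(-c2ccc(Cl)cc2OC)ccc2cc(C)cc(OC(C)=O)c12 | intermediate
16 | 1-[7-(4-chloro-2-methoxyphenyl)-1-hydroxy-8-methoxy-3-methylnaphthalen-2-yl]ethan-1-one | COc1c(-c2ccc(Cl)cc2OC)ccc2cc(C)c(C(C)=O)c(O)c12 | intermediate
17 | 1-[7-(4-chloro-2-hydroxyphenyl)-1,8-dihydroxy-3-methylnaphthalen-2-yl]ethan-1-one | CC(=O)c1c(C)cc2ccc(-c3ccc(Cl)cc3O)c(O)c2c1O | intermediate
18 | 4,4,5,5-tetramethyl-2-(2-methylprop-2-en-1-yl)-1,3,2-dioxaborolane | CC(=C)CB1OC(C)(C)C(C)(C)O1 | starting material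
19 | 1-{1,8-dihydroxy-7-[2-hydroxy-4-(2-methylprop-2-en-1-yl)phenyl]-3-methylnaphthalen-2-yl}ethan-1-one | CC(=O)c1c(C)cc2ccc(-c3ccc(CC(C)=C)cc3O)c(O)c2c1O | intermediate
20 | 1-{1,8-dihydroxy-7-[2-hydroxy-3-(hydroxymethyl)-4-(2-methylprop-2-en-1-yl)phenyl]-3-methylnaphthalen-2-yl}ethan-1-one | CC(=O)c1c(C)cc2ccc(-c3ccc(CC(C)=C)c(CO)c3O)c(O)c2c1O | intermediate
21 | 3-(7-acetyl-1,8-dihydroxy-6-methylnaphthalen-2-yl)-2-hydroxy-6-(2-methylprop-2-en-1-yl)benzaldehyde | CC(=O)c1c(C)cc2ccc(-c3ccc(CC(C)=C)c(C=O)c3O)c(O)c2c1O | intermediate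
22 | but-3-en-2-one | CC(=O)C=C | starting material
23 | 3-(7-acetyl-1,8-dihydroxy-6-methylnaphthalen-2-yl)-2-hydroxy-6-[(2E)-2-methyl-4-oxopent-2-en-1-yl]benzaldehyde | CC(=O)/C=C(\C)Cc1ccc(-c2ccc3cc(C)c(C(C)=O)c(O)c3c2O)c(O)c1C=O | intermediate
24 | 1-[(1S,2R)-7-(7-acetyl-1,8-dihydroxy-6-methylnaphthalen-2-yl)-1,8-dihydroxy-3-methyl-1,2-dihydronaphthalen-2-yl]ethan-1-one | CC(=O)c1c(C)cc2ccc(-c3ccc4c(c3O)[C@@H](O)[C@H](C(C)=O)C(C)=C4)c(O)c2c1O | target

**Step count and risks**

Total step count: 12. Longest linear sequence: 12 steps (1 to 24).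

Steps most likely to fail:

1. Step 12. Iminium and dienamine formation on the β,β-disubstituted enone may be slow, the facial discrimination at C1' may be insufficient, and the aldol may lose water and aromatise ring D. Fallback (known chemistry): set out from 23 and give up catalyst control. A catalytic amount of DBU in THF at 0 °C should form the extended enolate by deprotonation at C4', which adds through its α-carbon C2' to the aldehyde in the same 6-(enolexo)-exo-trig mode; this is a base-mediated intramolecular aldol addition, reversible and expected to settle on the trans isomer. It would give the racemic trans-aldol, that is 24 together with the enantiomeric (1R,2S)-aldol F1. Separation of the two by preparative HPLC on a chiral stationary phase returns to the route at 24.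

2. Step 11. Productive metathesis at the hindered 1,1-disubstituted alkene may be slow, ruthenium hydrides may move the methallyl double bond into conjugation with ring C, and the chelating polyphenol may arrest the catalyst. Fallback: set out from 17 and bring in the whole arm as a ketal-masked alkenylboronate, so that no metathesis is needed.
 - Zirconium-catalysed carboalumination of commercial pent-4-yn-2-ol (Me3Al, Cp2ZrCl2; then I2) should give racemic (4E)-5-iodo-4-methylpent-4-en-2-ol F2.
 - Dess–Martin oxidation should give (4E)-5-iodo-4-methylpent-4-en-2-one F3.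
 - Ketalisation with 1,2-bis(trimethylsilyloxy)ethane and catalytic TMSOTf at −78 °C should give 2-[(2E)-3-iodo-2-methylprop-2-en-1-yl]-2-methyl-1,3-dioxolane F4.
 - Miyaura borylation (B2pin2, PdCl2(PPh3)2, PPh3, KOPh, toluene, 50 °C) should give the alkenylboronate 2-methyl-2-[(2E)-2-methyl-3-(4,4,5,5-tetramethyl-1,3,2-dioxaborolan-2-yl)prop-2-en-1-yl]-1,3-dioxolane F5.
 - Suzuki coupling of F5 with 17 under the conditions of step 9 should give the ketal-protected styrene triol F6.
 - Formylation as in step 10 should give the ketal-protected aldehyde F7.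
 - Ketal hydrolysis (PPTS, acetone/H2O, rt) should give the (E)-β,γ-unsaturated keto aldehyde F8.
 - Under the conditions of step 12, F8 should enter the same dienamine, the C3'=C4' geometry equilibrating through the conjugated iminium ion, and the sequence comes back to the route at 24.

3. Step 5. The diketone enolate may be O-arylated or arylated twice, the crowded C8 methoxy group may steer the addition less cleanly than in simpler 3-alkoxyarynes, and the aldol may partly close in the other direction. Fallback: set out from 10 and build ring A by an aryne Diels–Alder reaction instead of an insertion.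
 - Deprotonation of commercial methyl 3-methylbut-2-enoate with LDA and trapping with TMSCl (THF, −78 °C) should give the vinylketene acetal [(1-methoxy-3-methylbuta-1,3-dien-1-yl)oxy]trimethylsilane F9.
 - Generation of the aryne from 10 (CsF, MeCN, rt) in the presence of F9 should give the cycloadduct 7-(4-chloro-2-methoxyphenyl)-1,8-dimethoxy-3-methyl-1-(trimethylsilyloxy)-1,4-dihydronaphthalene F10. The nucleophilic diene terminus should bond to C4a for the same electronic reason as in step 5.
 - Mild acid on work-up removes methanol and the silyl group, and aromatisation comes back to the route at 14.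

**Further compounds**

F1 | step 12 | 1-[(1R,2S)-7-(7-acetyl-1,8-dihydroxy-6-methylnaphthalen-2-yl)-1,8-dihydroxy-3-methyl-1,2-dihydronaphthalen-2-yl]ethan-1-one | CC(=O)c1c(C)cc2ccc(-c3ccc4c(c3O)[C@H](O)[C@@H](C(C)=O)C(C)=C4)c(O)c2c1O
F2 | step 11 | (4E)-5-iodo-4-methylpent-4-en-2-ol (racemic) | CC(O)C/C(C)=C/I
F3 | step 11 | (4E)-5-iodo-4-methylpent-4-en-2-one | CC(=O)C/C(C)=C/I
F4 | step 11 | 2-[(2E)-3-iodo-2-methylprop-2-en-1-yl]-2-methyl-1,3-dioxolane | CC1(C/C(C)=C/I)OCCO1
F5 | step 11 | 2-methyl-2-[(2E)-2-methyl-3-(4,4,5,5-tetramethyl-1,3,2-dioxaborolan-2-yl)prop-2-en-1-yl]-1,3-dioxolane | CC1(C/C(C)=C/B2OC(C)(C)C(C)(C)O2)OCCO1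
F6 | step 11 | 1-{1,8-dihydroxy-7-[2-hydroxy-4-[(1E)-2-methyl-3-(2-methyl-1,3-dioxolan-2-yl)prop-1-en-1-yl]phenyl]-3-methylnaphthalen-2-yl}ethan-1-one | CC(=O)c1c(C)cc2ccc(-c3ccc(/C=C(\C)CC4(C)OCCO4)cc3O)c(O)c2c1O
F7 | step 11 | 3-(7-acetyl-1,8-dihydroxy-6-methylnaphthalen-2-yl)-2-hydroxy-6-[(1E)-2-methyl-3-(2-methyl-1,3-dioxolan-2-yl)prop-1-en-1-yl]benzaldehyde | CC(=O)c1c(C)cc2ccc(-c3ccc(/C=C(\C)CC4(C)OCCO4)c(C=O)c3O)c(O)c2c1O
F8 | step 11 | 3-(7-acetyl-1,8-dihydroxy-6-methylnaphthalen-2-yl)-2-hydroxy-6-[(1E)-2-methyl-4-oxopent-1-en-1-yl]benzaldehyde | CC(=O)C/C(C)=C/c1ccc(-c2ccc3cc(C)c(C(C)=O)c(O)c3c2O)c(O)c1C=O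
F9 | step 5 | [(1-methoxy-3-methylbuta-1,3-dien-1-yl)oxy]trimethylsilane | COC(O[Si](C)(C)C)=CC(C)=C
F10 | step 5 | 7-(4-chloro-2-methoxyphenyl)-1,8-dimethoxy-3-methyl-1-(trimethylsilyloxy)-1,4-dihydronaphthalene | COc1c(-c2ccc(Cl)cc2OC)ccc2c1C(OC)(O[Si](C)(C)C)C=C(C)C2
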